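Everything rests on cutting the C2–C3 bond of pyran ring C. The target hides a redox pair. C4 is a plain CH2 on ring A, while C2–H is benzylic to electron-rich ring B, alpha to O1 and 1,5 to C4. The precursor is therefore a simple aryl benzyl ether carrying an ortho 2-nitrovinyl group, assembled from a salicylaldehyde, a benzyl chloride and nitromethane. In one operation a 1,5-hydride shift from C2 to C4 creates an oxocarbenium/nitronate pair that collapses to the C2–C3 bond and closes ring C. A Nef reaction gives the flavan-3-one. Transfer hydrogenation under dynamic kinetic resolution then sets C2 and C3 (2R,3R, cis) together.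

Key step: step 4

Remark: flavan numbering is used throughout (O1, C2, C3, C4, C4a to C8a; ring A fused, ring B on C2, ring C the pyran).
Assumption: in step 6 the (R,R) catalyst is chosen on the model that the C2 side of the ketone (aryl group and ether oxygen) takes the place of the aryl group of an aryl alkyl ketone. Should the first run show the opposite sense, the (S,S) catalyst is used instead.

Step 1
Reactants: 1 3,5-bis(benzyloxy)phenol
Product: 3 2,4-bis(benzyloxy)-6-hydroxybenzaldehyde, via salicyl alcohol 2 (not isolated)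
Conditions: MgCl2, Et3N, (CH2O)n, MeCN, reflux; then 1 M HCl
Reagents that add atoms: paraformaldehyde (reacts as formaldehyde), C=O
Why: Casnati-Skattebøl ortho-formylation: the magnesium phenoxide of 1 binds formaldehyde and delivers it only ortho to the phenol oxygen (the two ortho positions are equivalent), and a second formaldehyde takes up hydride from the magnesium alkoxide of 2 to give the aldehyde, while the benzyl ethers are inert.

Step 2
Reactants: 3 2,4-bis(benzyloxy)-6-hydroxybenzaldehyde; 4 3,4-bis(benzyloxy)benzyl chloride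
Product: 5 2,4-bis(benzyloxy)-6-{[3,4-bis(benzyloxy)benzyl]oxy}benzaldehyde
Conditions: K2CO3, NaI (cat.), DMF, 60 °C
Reagents that add atoms: none
Why: Williamson ether synthesis: the last, hydrogen-bonded phenol of 3 is alkylated by the reactive benzylic chloride under iodide catalysis, which installs the future O1-C2 bond and ring B.

Step 3
Reactants: 5 2,4-bis(benzyloxy)-6-{[3,4-bis(benzyloxy)benzyl]oxy}benzaldehyde; 6 nitromethane
Product: 8 1,5-bis(benzyloxy)-3-{[3,4-bis(benzyloxy)benzyl]oxy}-2-[(E)-2-nitrovinyl]benzene, via nitroaldol 7 (not isolated)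
Conditions: NH4OAc (0.5 equiv), MeNO2 (solvent), 95 °C
Reagents that add atoms: none
Why: Henry reaction followed by dehydration in the same flask: ammonium acetate catalyses nitroaldol addition and loss of water, conjugation with ring A makes the E alkene the stable product, and nitromethane supplies C3.

Step 4
Reactants: 8 1,5-bis(benzyloxy)-3-{[3,4-bis(benzyloxy)benzyl]oxy}-2-[(E)-2-nitrovinyl]benzene
Product: 10 5,7-bis(benzyloxy)-2-[3,4-bis(benzyloxy)phenyl]-3-nitrochromane (racemic, C2/C3 diastereomers, trans expected to prevail), via oxocarbenium-nitronate zwitterion 9 (not isolated)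
Conditions: Sc(OTf)3 (20 mol %), 4 Å MS, ClCH2CH2Cl, 70 °C
Reagents that add atoms: none
Why: Proposed new method: Sc(OTf)3 binds the nitro group of 8 and raises the hydride affinity of C4, so that one of the two C2 hydrogens, which is benzylic to electron-rich ring B, alpha to O1 and 1,5 to C4, migrates suprafacially as hydride through a six-membered transition state and gives zwitterion 9, an O1=C2 oxocarbenium ion paired with a C3 nitronate. The nitronate carbon C3 then attacks C2 and forms the C2-C3 bond, a 6-endo-trig closure at the oxocarbenium ion (enolexo for the nitronate) that completes ring C and leaves C4 as the CH2 group of the target. The closest known reaction type is the Lewis-acid-catalysed 1,5-hydride shift/ring closure (internal redox reaction, the oxygen version of the tert-amino effect) of ortho-benzyloxybenzylidene malonates to 2-arylchroman-3,3-dicarboxylates; new here is the singly activated nitrovinyl acceptor, intrinsically the stronger electrophile of the two. C2 and C3 form without absolute control and probably trans with both groups equatorial, which does not matter because C3 becomes a carbonyl carbon in step 5 and C2 is equilibrated in step 6. The step needs site selectivity between the C2 hydrogens and those of the 5-O-benzyl group, which are also 1,5 to C4, and the para-benzyloxy group of ring B secures it by stabilising the cation at C2 far more than a plain phenyl ring could. It also needs hydride transfer to outrun ionisation or hydrolysis of the benzyl aryl ether, which is why a mild oxophilic triflate, molecular sieves and no protic acid are used.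

Step 5
Reactants: 10 5,7-bis(benzyloxy)-2-[3,4-bis(benzyloxy)phenyl]-3-nitrochromane
Product: 13 5,7-bis(benzyloxy)-2-[3,4-bis(benzyloxy)phenyl]chroman-3-one (racemic), via sodium nitronate 11 (not isolated), via flavan-3-imine 12 (not isolated)
Conditions: NaOMe (1.05 equiv), THF/MeOH, 0 °C, 10 min; then added to aq. TiCl3 (4.5 equiv)/NH4OAc (pH about 6), 0 °C to rt
Reagents that add atoms: water, O
Why: Reductive Nef reaction: brief deprotonation at C3 gives nitronate 11, trivalent titanium removes both N-O bonds to give imine 12, and the buffered water hydrolyses it to the ketone, which erases the C3 stereocentre and leaves the benzyl ethers untouched.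

Step 6
Reactants: 13 5,7-bis(benzyloxy)-2-[3,4-bis(benzyloxy)phenyl]chroman-3-one
Product: 14 (2R,3R)-5,7-bis(benzyloxy)-2-[3,4-bis(benzyloxy)phenyl]chroman-3-ol (tetra-O-benzyl-(−)-epicatechin, 2,3-cis)
Conditions: RuCl(p-cymene)[(R,R)-TsDPEN] (2 mol %), HCO2H/Et3N (5:2), CH2Cl2, 35 °C
Reagents that add atoms: none
Why: Noyori asymmetric transfer hydrogenation under dynamic kinetic resolution, as known for alpha-aryl cyclic ketones: Et3N racemises the doubly activated C2 through the enol faster than reduction, and the chiral ruthenium hydride should reduce only the (2R) ketone on the Si face of C3, anti to the C2 aryl group, so that C3 (R) is set by the catalyst, the cis relation by the substrate and C2 (R) by the resolution.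

Step 7
Reactants: 14 (2R,3R)-5,7-bis(benzyloxy)-2-[3,4-bis(benzyloxy)phenyl]chroman-3-ol; 15 4-(benzyloxy)-3-methoxybenzoic acid
Product: 16 (2R,3R)-5,7-bis(benzyloxy)-2-[3,4-bis(benzyloxy)phenyl]chroman-3-yl 4-(benzyloxy)-3-methoxybenzoate
Conditions: DCC, DMAP (cat.), CH2Cl2, rt
Reagents that add atoms: none
Why: Steglich esterification: the DCC-activated acid is passed on by DMAP to the axial 3-OH, no bond to C2 or C3 is broken, and the configuration is kept.

Step 8
Reactants: 16 (2R,3R)-5,7-bis(benzyloxy)-2-[3,4-bis(benzyloxy)phenyl]chroman-3-yl 4-(benzyloxy)-3-methoxybenzoate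
Product: 17 (2R,3R)-2-(3,4-dihydroxyphenyl)-5,7-dihydroxychroman-3-yl 4-hydroxy-3-methoxybenzoate ((−)-epicatechin 3-O-vanillate, CNP0302437.1)
Conditions: H2 (1 atm), Pd(OH)2/C, THF/MeOH, rt
Reagents that add atoms: none
Why: Catalytic hydrogenolysis: the five acyclic O-benzyl groups are cleaved at balloon pressure, while the ester and the cyclic benzylic C2-O1 bond of flavans persist under such mild neutral conditions, so C2 and C3 stay as set.

Compound list
1 | 3,5-bis(benzyloxy)phenol | Oc1cc(OCc2ccccc2)cc(OCc2ccccc2)c1 | starting material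
2 | 3,5-bis(benzyloxy)-2-(hydroxymethyl)phenol (salicyl alcohol, present as its magnesium salt) | OCc1c(O)cc(OCc2ccccc2)cc1OCc1ccccc1 | intermediate
3 | 2,4-bis(benzyloxy)-6-hydroxybenzaldehyde | O=Cc1c(O)cc(OCc2ccccc2)cc1OCc1ccccc1 | intermediate
4 | 3,4-bis(benzyloxy)benzyl chloride | ClCc1ccc(OCc2ccccc2)c(OCc2ccccc2)c1 | starting material
5 | 2,4-bis(benzyloxy)-6-{[3,4-bis(benzyloxy)benzyl]oxy}benzaldehyde | O=Cc1c(OCc2ccc(OCc3ccccc3)c(OCc3ccccc3)c2)cc(OCc2ccccc2)cc1OCc1ccccc1 | intermediate
6 | nitromethane | C[N+](=O)[O-] | starting material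
7 | 1-(2,4-bis(benzyloxy)-6-{[3,4-bis(benzyloxy)benzyl]oxy}phenyl)-2-nitroethanol (racemic nitroaldol) | O=[N+]([O-])CC(O)c1c(OCc2ccc(OCc3ccccc3)c(OCc3ccccc3)c2)cc(OCc2ccccc2)cc1OCc1ccccc1 | intermediate
8 | 1,5-bis(benzyloxy)-3-{[3,4-bis(benzyloxy)benzyl]oxy}-2-[(E)-2-nitrovinyl]benzene | O=[N+]([O-])/C=C/c1c(OCc2ccc(OCc3ccccc3)c(OCc3ccccc3)c2)cc(OCc2ccccc2)cc1OCc1ccccc1 | intermediate
9 | zwitterion: O1=C2 oxocarbenium ion and C3 nitronate after the hydride shift (scandium-bound in the flask) | [O-][N+]([O-])=CCc1c(OCc2ccccc2)cc(OCc2ccccc2)cc1[O+]=Cc1ccc(OCc2ccccc2)c(OCc2ccccc2)c1 | intermediate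
10 | 5,7-bis(benzyloxy)-2-[3,4-bis(benzyloxy)phenyl]-3-nitrochromane (racemic, diastereomer mixture, no descriptor assigned) | O=[N+]([O-])C1Cc2c(OCc3ccccc3)cc(OCc3ccccc3)cc2OC1c1ccc(OCc2ccccc2)c(OCc2ccccc2)c1 | intermediate
11 | sodium nitronate of 10 (racemic at C2) | [Na+].[O-][N+]([O-])=C1Cc2c(OCc3ccccc3)cc(OCc3ccccc3)cc2OC1c1ccc(OCc2ccccc2)c(OCc2ccccc2)c1 | intermediate
12 | 5,7-bis(benzyloxy)-2-[3,4-bis(benzyloxy)phenyl]chroman-3-imine (racemic at C2) | N=C1Cc2c(OCc3ccccc3)cc(OCc3ccccc3)cc2OC1c1ccc(OCc2ccccc2)c(OCc2ccccc2)c1 | intermediate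
13 | 5,7-bis(benzyloxy)-2-[3,4-bis(benzyloxy)phenyl]chroman-3-one (racemic, C2 labile to base) | O=C1Cc2c(OCc3ccccc3)cc(OCc3ccccc3)cc2OC1c1ccc(OCc2ccccc2)c(OCc2ccccc2)c1 | intermediate
14 | (2R,3R)-5,7-bis(benzyloxy)-2-[3,4-bis(benzyloxy)phenyl]chroman-3-ol | O[C@@H]1Cc2c(OCc3ccccc3)cc(OCc3ccccc3)cc2O[C@@H]1c1ccc(OCc2ccccc2)c(OCc2ccccc2)c1 | intermediate
15 | 4-(benzyloxy)-3-methoxybenzoic acid | COc1cc(C(=O)O)ccc1OCc1ccccc1 | starting material
16 | (2R,3R)-5,7-bis(benzyloxy)-2-[3,4-bis(benzyloxy)phenyl]chroman-3-yl 4-(benzyloxy)-3-methoxybenzoate | COc1cc(C(=O)O[C@@H]2Cc3c(OCc4ccccc4)cc(OCc4ccccc4)cc3O[C@@H]2c2ccc(OCc3ccccc3)c(OCc3ccccc3)c2)ccc1OCc1ccccc1 | intermediate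
17 | (2R,3R)-2-(3,4-dihydroxyphenyl)-5,7-dihydroxychroman-3-yl 4-hydroxy-3-methoxybenzoate | COc1cc(C(=O)O[C@@H]2Cc3c(O)cc(O)cc3O[C@@H]2c2ccc(O)c(O)c2)ccc1O | target

Total step count: 8. Longest linear sequence: 8 steps (1 to 17). Compounds 4, 6 and 15 enter as purchased.

Steps most likely to fail

1. Step 4 (bears the label Proposed new method).
- What may go wrong: the three alkoxy groups of ring A lower the hydride affinity of C4. Hydride transfer may then be slower than Lewis-acid ionisation of the electron-rich benzyl aryl ether, or hydride may be donated from the 5-O-benzyl group instead.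
- Fallback: known chemistry that closes ring C at the same C2–C3 bond, here as an alkene. It sets out from 1 and comes back at 13.
- Phenol 1 is O-allylated (allyl bromide, K2CO3, acetone) to 1-(allyloxy)-3,5-bis(benzyloxy)benzene F1.
- An aromatic Claisen rearrangement (N,N-diethylaniline, 190 °C, both ortho positions equivalent) gives 2-allyl-3,5-bis(benzyloxy)phenol F2.
- Steglich esterification with purchased 3,4-bis(benzyloxy)benzoic acid gives 2-allyl-3,5-bis(benzyloxy)phenyl 3,4-bis(benzyloxy)benzoate F3.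
- Petasis methylenation (Cp2TiMe2, toluene, 75 °C) turns the ester carbonyl into the enol ether 2-allyl-1,5-bis(benzyloxy)-3-({1-[3,4-bis(benzyloxy)phenyl]vinyl}oxy)benzene F4.
- Ring-closing metathesis with second-generation Grubbs catalyst (toluene, 80 °C) gives 5,7-bis(benzyloxy)-2-[3,4-bis(benzyloxy)phenyl]-4H-chromene F5.
- Hydroboration-oxidation (BH3·THF, then NaOH/H2O2) places oxygen on C3 and gives (±)-trans-5,7-bis(benzyloxy)-2-[3,4-bis(benzyloxy)phenyl]chroman-3-ol F6.
- Dess-Martin oxidation of F6 gives 13.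

2. Step 5.
- What may go wrong: once the nitronate is formed it may expel the O1 phenoxide by retro-oxa-Michael reaction. Ring C would then open before the reduction takes place.
- Fallback: it avoids any carbanion at C3, sets out from 10 and comes back at 13.
- The nitro group is reduced under acidic conditions (Zn, AcOH/THF, rt) to 5,7-bis(benzyloxy)-2-[3,4-bis(benzyloxy)phenyl]chroman-3-amine F7.
- F7 is deaminated oxidatively by transamination with 3,5-di-tert-butyl-1,2-benzoquinone (MeOH/THF, rt), followed by hydrolysis with aqueous oxalic acid in the same flask, to give 13.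

3. Step 6.
- What may go wrong: epimerisation at C2 may be slower than reduction. Facial discrimination may also be poor for a ketone that bears no aryl group on the carbonyl carbon. Either would erode enantiomeric or cis purity.
- Fallback: substrate-controlled reduction followed by classical resolution. It sets out from 13 and comes back at 14.
- LiBH(s-Bu)3 (THF, −78 °C) attacks anti to the C2 aryl group and gives (±)-cis-5,7-bis(benzyloxy)-2-[3,4-bis(benzyloxy)phenyl]chroman-3-ol F8.
- Steglich esterification with (S)-2-methoxy-2-phenylacetic acid gives two diastereomeric esters, separated by chromatography or crystallisation. They are the (2R,3R)-chroman-3-yl (S)-2-methoxy-2-phenylacetate F9, which is kept, and the (2S,3S)-chroman-3-yl (S)-2-methoxy-2-phenylacetate F10, which is removed.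
- Saponification of F9 (LiOH, THF/MeOH/H2O) gives 14. C2 cannot epimerise here because the 4'-oxygen is benzylated.

Further compounds
F1 | step 4 | 1-(allyloxy)-3,5-bis(benzyloxy)benzene | C=CCOc1cc(OCc2ccccc2)cc(OCc2ccccc2)c1
F2 | step 4 | 2-allyl-3,5-bis(benzyloxy)phenol | C=CCc1c(O)cc(OCc2ccccc2)cc1OCc1ccccc1
F3 | step 4 | 2-allyl-3,5-bis(benzyloxy)phenyl 3,4-bis(benzyloxy)benzoate | C=CCc1c(OC(=O)c2ccc(OCc3ccccc3)c(OCc3ccccc3)c2)cc(OCc2ccccc2)cc1OCc1ccccc1
F4 | step 4 | 2-allyl-1,5-bis(benzyloxy)-3-({1-[3,4-bis(benzyloxy)phenyl]vinyl}oxy)benzene | C=CCc1c(OC(=C)c2ccc(OCc3ccccc3)c(OCc3ccccc3)c2)cc(OCc2ccccc2)cc1OCc1ccccc1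
F5 | step 4 | 5,7-bis(benzyloxy)-2-[3,4-bis(benzyloxy)phenyl]-4H-chromene | C1(c2ccc(OCc3ccccc3)c(OCc3ccccc3)c2)=CCc2c(OCc3ccccc3)cc(OCc3ccccc3)cc2O1
F6 | step 4 | (±)-trans-5,7-bis(benzyloxy)-2-[3,4-bis(benzyloxy)phenyl]chroman-3-ol (both enantiomers) | O[C@H]1Cc2c(OCc3ccccc3)cc(OCc3ccccc3)cc2O[C@@H]1c1ccc(OCc2ccccc2)c(OCc2ccccc2)c1.O[C@@H]1Cc2c(OCc3ccccc3)cc(OCc3ccccc3)cc2O[C@H]1c1ccc(OCc2ccccc2)c(OCc2ccccc2)c1
F7 | step 5 | 5,7-bis(benzyloxy)-2-[3,4-bis(benzyloxy)phenyl]chroman-3-amine (racemic, diastereomer mixture) | NC1Cc2c(OCc3ccccc3)cc(OCc3ccccc3)cc2OC1c1ccc(OCc2ccccc2)c(OCc2ccccc2)c1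
F8 | step 6 | (±)-cis-5,7-bis(benzyloxy)-2-[3,4-bis(benzyloxy)phenyl]chroman-3-ol (both enantiomers) | O[C@@H]1Cc2c(OCc3ccccc3)cc(OCc3ccccc3)cc2O[C@@H]1c1ccc(OCc2ccccc2)c(OCc2ccccc2)c1.O[C@H]1Cc2c(OCc3ccccc3)cc(OCc3ccccc3)cc2O[C@H]1c1ccc(OCc2ccccc2)c(OCc2ccccc2)c1
F9 | step 6 | (2R,3R)-5,7-bis(benzyloxy)-2-[3,4-bis(benzyloxy)phenyl]chroman-3-yl (S)-2-methoxy-2-phenylacetate | CO[C@H](C(=O)O[C@@H]1Cc2c(OCc3ccccc3)cc(OCc3ccccc3)cc2O[C@@H]1c1ccc(OCc2ccccc2)c(OCc2ccccc2)c1)c1ccccc1
F10 | step 6 | (2S,3S)-5,7-bis(benzyloxy)-2-[3,4-bis(benzyloxy)phenyl]chroman-3-yl (S)-2-methoxy-2-phenylacetate | CO[C@H](C(=O)O[C@H]1Cc2c(OCc3ccccc3)cc(OCc3ccccc3)cc2O[C@H]1c1ccc(OCc2ccccc2)c(OCc2ccccc2)c1)c1ccccc1
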